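The dihydropyran is disconnected to a 2H-pyranone that arises by Achmatowicz oxidation of a tertiary 5-methylfuryl carbinol. The step exploits the O1–C2–C3=C4–C5(O)–C6 array of the pyran ring: the furan carbons become C2–C5, the carbinol carbon becomes C6 and its hydroxyl becomes O1. One oxidation therefore closes the pyran ring through O1–C2 and delivers the C5 oxygen and the C3=C4 alkene at the right oxidation level. The precursor, (R)-1-[(S)-cyclohex-2-en-1-yl]-1-(5-methylfuran-2-yl)ethanol, carries C6 and C1' from a single allylboration; its ring alkene (C5'=C6') is the handle from which C5' and C4' are later built.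

Key step: step 3

Remark on locants: the target locants are used for every intermediate. The pyran is O1, C2 (future CMe2), C3=C4, C5 (carbinol carbon), C6 (C–CH3 carbon). The carbocycle is C1' (on C6) to C6', with C4' the future C(CH3)Cl and C5' the future CHBr; in the cyclohex-2-enyl compounds the alkene is C5'=C6'. Stereodescriptors refer to these locants. Pyr = (5R,6R)-5-(tert-butyldimethylsilyloxy)-2,2,6-trimethyl-5,6-dihydro-2H-pyran-6-yl.

Assumption: the (S,S) ligand written in step 1 stands for the antipode that delivers the (R)-boronate; if the sense of induction is the opposite, the (R,R) ligand is taken.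

Assumption: the ketal carbon C2 is carried as a mixture of epimers until it becomes CMe2, and C4' of the monochloro ketone as a mixture until it is methylated; the SMILES leave these centres undefined.

Step 1
Reactants: 1 cyclohexa-1,3-diene; 2 bis(pinacolato)diboron
Product: 3 (R)-2-(cyclohex-2-en-1-yl)-4,4,5,5-tetramethyl-1,3,2-dioxaborolane
Conditions: CuCl (5 mol %), KOt-Bu (5 mol %), (S,S)-Me-DuPhos (5 mol %), MeOH (2 equiv), THF, −20 °C
Reagents that add atoms: none
Why: Copper-catalysed asymmetric protoboration of a 1,3-diene, in which a bisphosphine complex of monovalent copper boryl adds across one alkene and methanol protonates the allylcopper at the γ-carbon, should give the allylic boronate with the ligand choosing the alkene face and hence the boron-bearing stereocentre.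

Step 2
Reactants: 3 (R)-2-(cyclohex-2-en-1-yl)-4,4,5,5-tetramethyl-1,3,2-dioxaborolane; 4 2-acetyl-5-methylfuran
Product: 8 (R)-1-[(S)-cyclohex-2-en-1-yl]-1-(5-methylfuran-2-yl)ethanol, via lithium borate complex 5 (not isolated), via borinic ester 6 (not isolated), via boronate adduct 7 (not isolated)
Conditions: n-BuLi, THF, −78 °C; (CF3CO)2O, −78 °C; then 4, −78 °C → rt; aq. NaOH work-up
Reagents that add atoms: none
Why: Ketone allylboration by the activated borinic ester 6 through a closed six-membered chair transition state (held at −78 °C so that no 1,3-boron shift erodes the stereocentre) should form C6–C1' on the ring face that carried boron with furyl equatorial and methyl axial, so that the boronate configuration is relayed to C1' (S) and the chair fixes C6 (R).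

Step 3
Reactants: 8 (R)-1-[(S)-cyclohex-2-en-1-yl]-1-(5-methylfuran-2-yl)ethanol
Product: 10 (6R,1'S)-6-(cyclohex-2-en-1-yl)-2-hydroxy-2,6-dimethyl-2H-pyran-5(6H)-one (C2 epimers), via Z-enedione 9 (not isolated)
Conditions: NBS (1.05 equiv), NaHCO3, THF/H2O (4:1), 0 °C
Reagents that add atoms: water (SMILES: O)
Why: Electrophilic bromine adds to an α-carbon of the electron-rich furan, water adds at the other α-carbon and the 2,5-dihydrofuran collapses with loss of HBr to the Z-enedione 9, whose C6 hydroxyl then adds to the C2 methyl ketone; this is the Achmatowicz rearrangement, well established for tertiary furyl carbinols and for 5-alkylfurans. The pyran ring closes by 6-exo-trig hemiketalisation, so the crowded O1–C2 bond forms by reversible carbonyl addition and not by substitution at a tertiary carbon. The only new stereocentre is the C2 hemiketal carbon; it is not controlled and need not be, because C2 becomes trigonal again in step 9 and ends as CMe2. The step needs chemoselective oxidation of the furan in the presence of the C5'=C6' alkene, which the much higher nucleophilicity of the 2,5-dialkylfuran should secure with one equivalent of NBS at 0 °C in buffered medium. C6 and C1' are untouched because no bond to either is broken.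

Step 4
Reactants: 10 (6R,1'S)-6-(cyclohex-2-en-1-yl)-2-hydroxy-2,6-dimethyl-2H-pyran-5(6H)-one
Product: 11 (6R,1'S)-6-(cyclohex-2-en-1-yl)-2-methoxy-2,6-dimethyl-2H-pyran-5(6H)-one (C2 epimers)
Conditions: HC(OMe)3 (3 equiv), BF3·OEt2 (0.1 equiv), CH2Cl2, −20 → 0 °C
Reagents that add atoms: trimethyl orthoformate (SMILES: COC(OC)OC)
Why: Lewis-acid-catalysed ketalisation of the anomeric hydroxyl with an orthoester, through the C2 oxocarbenium ion, should lock the ring form so that no open-chain enedione is present in the reduction that follows.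

Step 5
Reactants: 11 (6R,1'S)-6-(cyclohex-2-en-1-yl)-2-methoxy-2,6-dimethyl-2H-pyran-5(6H)-one
Product: 12 (5S,6R,1'S)-6-(cyclohex-2-en-1-yl)-2-methoxy-2,6-dimethyl-5,6-dihydro-2H-pyran-5-ol
Conditions: NaBH4, CeCl3·7H2O, MeOH, −78 °C
Reagents that add atoms: none
Why: Luche 1,2-reduction should deliver hydride to C5 anti to the pseudoaxial C6 methyl group (the larger cyclohexenyl group sits pseudoequatorial), giving the alcohol with hydroxyl cis to that methyl group, which is the C5 epimer (5S) of what the target needs.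

Step 6
Reactants: 12 (5S,6R,1'S)-6-(cyclohex-2-en-1-yl)-2-methoxy-2,6-dimethyl-5,6-dihydro-2H-pyran-5-ol
Product: 14 (5R,6R,1'S)-6-(cyclohex-2-en-1-yl)-2-methoxy-2,6-dimethyl-5,6-dihydro-2H-pyran-5-yl 4-nitrobenzoate, via alkoxyphosphonium salt 13 (not isolated)
Conditions: 4-nitrobenzoic acid, PPh3, DIAD, THF, 0 → 40 °C
Reagents that add atoms: 4-nitrobenzoic acid (SMILES: O=C(O)c1ccc(cc1)[N+](=O)[O-])
Why: Mitsunobu esterification, in which the carboxylate displaces the C5 alkoxyphosphonium group by SN2 from the open face anti to the C6 methyl group, should invert C5 to the required 5R configuration, as is routine for allylic alcohols of 2,3-unsaturated pyranosides.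

Step 7
Reactants: 14 (5R,6R,1'S)-6-(cyclohex-2-en-1-yl)-2-methoxy-2,6-dimethyl-5,6-dihydro-2H-pyran-5-yl 4-nitrobenzoate
Product: 15 (5R,6R,1'S)-6-(cyclohex-2-en-1-yl)-2-methoxy-2,6-dimethyl-5,6-dihydro-2H-pyran-5-ol
Conditions: K2CO3, MeOH, 0 °C → rt
Reagents that add atoms: none
Why: Base-catalysed transesterification of the activated aryl ester frees the 5R alcohol at the acyl carbon, so neither C5 nor the ketal is affected.

Step 8
Reactants: 15 (5R,6R,1'S)-6-(cyclohex-2-en-1-yl)-2-methoxy-2,6-dimethyl-5,6-dihydro-2H-pyran-5-ol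
Product: 16 (5R,6R,1'S)-5-(tert-butyldimethylsilyloxy)-6-(cyclohex-2-en-1-yl)-2-methoxy-2,6-dimethyl-5,6-dihydro-2H-pyran
Conditions: TBSCl, imidazole, DMAP (cat.), DMF, 40 °C
Reagents that add atoms: tert-butyldimethylsilyl chloride (SMILES: CC(C)(C)[Si](C)(C)Cl)
Why: Silyl ether formation under basic conditions protects the hindered C5 hydroxyl for the organometallic and oxidation steps and leaves the acid-labile allylic ketal intact.

Step 9
Reactants: 16 (5R,6R,1'S)-5-(tert-butyldimethylsilyloxy)-6-(cyclohex-2-en-1-yl)-2-methoxy-2,6-dimethyl-5,6-dihydro-2H-pyran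
Product: 17 (5R,6R,1'S)-5-(tert-butyldimethylsilyloxy)-6-(cyclohex-2-en-1-yl)-2,2,6-trimethyl-5,6-dihydro-2H-pyran
Conditions: AlMe3 (3 equiv), CH2Cl2, −78 → 0 °C; aq. potassium sodium tartrate work-up
Reagents that add atoms: trimethylaluminium (SMILES: C[Al](C)C)
Why: Lewis-acid-mediated substitution of a ketal by an organoaluminium reagent, in which AlMe3 ionises the allylic ketal to the C2 oxocarbenium ion and returns methyl to C2 within the ion pair, should give the gem-dimethyl carbon, which is not a stereocentre.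

Step 10
Reactants: 17 (5R,6R,1'S)-5-(tert-butyldimethylsilyloxy)-6-(cyclohex-2-en-1-yl)-2,2,6-trimethyl-5,6-dihydro-2H-pyran
Product: 19 (1'S,5'S)-1'-Pyr-cyclohexan-5'-ol, via B-alkyl-9-BBN 18 (not isolated)
Conditions: 9-BBN (1.5 equiv), THF, 0 °C → rt; then NaOH, H2O2, 0 °C
Reagents that add atoms: hydrogen peroxide (SMILES: OO)
Why: Hydroboration–oxidation with the bulky borane should place boron on C5', the alkene carbon remote from the heavily substituted C1', anti to that substituent, while the hindered and oxygen-deactivated pyran alkene stays intact; the C5' configuration is erased in step 11 and is of no consequence.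

Step 11
Reactants: 19 (1'S,5'S)-1'-Pyr-cyclohexan-5'-ol
Product: 20 (1'S)-1'-Pyr-cyclohexan-5'-one
Conditions: Dess–Martin periodinane, NaHCO3, CH2Cl2, rt
Reagents that add atoms: none
Why: Dess–Martin oxidation converts the secondary alcohol into the C5' ketone under buffered, near-neutral conditions that spare the silyl ether and the allylic ring ether.

Step 12
Reactants: 20 (1'S)-1'-Pyr-cyclohexan-5'-one
Product: 22 (1'S)-4'-chloro-1'-Pyr-cyclohexan-5'-one (C4' epimers), via lithium enolate 21 (not isolated)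
Conditions: LiN(i-Pr)2 (1.1 equiv), THF, −78 °C; then TsCl (1.2 equiv), −78 → 0 °C
Reagents that add atoms: 4-toluenesulfonyl chloride (SMILES: Cc1ccc(cc1)S(=O)(=O)Cl)
Why: Kinetic deprotonation by the hindered amide should occur at C4', away from C6' which is flanked by the bulky C1' substituent, and the enolate is then chlorinated by the sulfonyl chloride acting as an electrophilic chlorine donor (enolate α-chlorination); the C4' configuration does not matter because the centre is made trigonal again in step 13.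

Step 13
Reactants: 22 (1'S)-4'-chloro-1'-Pyr-cyclohexan-5'-one
Product: 24 (1'S,4'S)-4'-chloro-4'-methyl-1'-Pyr-cyclohexan-5'-one, via lithium chloro-enolate 23 (not isolated)
Conditions: LiN(SiMe3)2 (1.1 equiv), THF, −78 °C; then MeI (5 equiv), DMPU, −78 → −30 °C
Reagents that add atoms: iodomethane (SMILES: CI)
Why: Deprotonation at the more acidic chlorine-bearing C4' and C-alkylation of the resulting enolate should follow the stereoelectronic preference for axial attack on a cyclohexanone enolate whose C1' substituent is equatorial, which places methyl axial and chlorine equatorial (4'S).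

Step 14
Reactants: 24 (1'S,4'S)-4'-chloro-4'-methyl-1'-Pyr-cyclohexan-5'-one
Product: 25 (1'S,4'S,5'R)-4'-chloro-4'-methyl-1'-Pyr-cyclohexan-5'-ol
Conditions: LiBH(s-Bu)3, THF, −78 °C; H2O quench
Reagents that add atoms: none
Why: Ketone reduction with a bulky trialkylborohydride, which attacks from the equatorial direction even next to an axial α-methyl group (as with 4,4-dimethyl-3-ketosteroids), should give the axial C5' alcohol cis to chlorine (5'R), set up for displacement with inversion.

Step 15
Reactants: 25 (1'S,4'S,5'R)-4'-chloro-4'-methyl-1'-Pyr-cyclohexan-5'-ol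
Product: 27 (1'S,4'S,5'S)-5'-bromo-4'-chloro-4'-methyl-1'-Pyr-cyclohexane, via alkoxyphosphonium bromide 26 (not isolated)
Conditions: CBr4, PPh3, toluene, 60 °C
Reagents that add atoms: carbon tetrabromide (SMILES: BrC(Br)(Br)Br)
Why: In the Appel reaction bromide displaces the axial oxyphosphonium group from the equatorial side (SN2 with inversion), giving the equatorial 5'S bromide trans to chlorine, and the gauche chlorine cannot participate because it is not antiperiplanar to the leaving group.

Step 16
Reactants: 27 (1'S,4'S,5'S)-5'-bromo-4'-chloro-4'-methyl-1'-Pyr-cyclohexane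
Product: 28 (2R,3R)-2-[(1S,3S,4S)-3-bromo-4-chloro-4-methylcyclohexyl]-2,6,6-trimethyl-3,6-dihydro-2H-pyran-3-ol
Conditions: HF·pyridine, pyridine, THF, 0 °C → rt
Reagents that add atoms: none
Why: Fluoride-mediated desilylation under buffered acidic conditions removes the silyl ether without base, so neither the secondary bromide nor the tertiary chloride is exposed to elimination.

Compound list

1 | cyclohexa-1,3-diene | C1=CC=CCC1 | starting material
2 | bis(pinacolato)diboron | CC1(C)OB(OC1(C)C)B1OC(C)(C)C(C)(C)O1 | starting material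
3 | (R)-2-(cyclohex-2-en-1-yl)-4,4,5,5-tetramethyl-1,3,2-dioxaborolane | CC1(C)OB(OC1(C)C)[C@@H]2CCCC=C2 | intermediate
4 | 2-acetyl-5-methylfuran | CC(=O)c1ccc(C)o1 | starting material
5 | lithium (R)-butyl(cyclohex-2-en-1-yl)(pinacolato)borate (ate complex; not isolated) | [Li+].CCCC[B-]1(OC(C)(C)C(C)(C)O1)[C@@H]2CCCC=C2 | intermediate
6 | 2,3-dimethyl-3-(trifluoroacetoxy)butan-2-yl (R)-butyl(cyclohex-2-en-1-yl)borinate (not isolated) | CCCCB(OC(C)(C)C(C)(C)OC(=O)C(F)(F)F)[C@@H]1CCCC=C1 | intermediate
7 | butylboronic acid mixed diester of the (R,S)-carbinol alkoxide and pinacol mono(trifluoroacetate) (not isolated) | Cc1ccc(o1)[C@](C)(OB(CCCC)OC(C)(C)C(C)(C)OC(=O)C(F)(F)F)[C@H]2CCCC=C2 | intermediate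
8 | (R)-1-[(S)-cyclohex-2-en-1-yl]-1-(5-methylfuran-2-yl)ethanol | Cc1ccc(o1)[C@](C)(O)[C@H]2CCCC=C2 | intermediate
9 | (3Z,6R)-6-[(S)-cyclohex-2-en-1-yl]-6-hydroxyhept-3-ene-2,5-dione (not isolated) | CC(=O)/C=C\C(=O)[C@](C)(O)[C@H]1CCCC=C1 | intermediate
10 | (6R,1'S)-6-(cyclohex-2-en-1-yl)-2-hydroxy-2,6-dimethyl-2H-pyran-5(6H)-one, C2 epimers; by ring-priority numbering (2R)-2-[(1S)-cyclohex-2-en-1-yl]-6-hydroxy-2,6-dimethyl-2H-pyran-3(6H)-one | CC1(O)C=CC(=O)[C@@](C)([C@H]2CCCC=C2)O1 | intermediate
11 | (6R,1'S)-6-(cyclohex-2-en-1-yl)-2-methoxy-2,6-dimethyl-2H-pyran-5(6H)-one, C2 epimers | COC1(C)C=CC(=O)[C@@](C)([C@H]2CCCC=C2)O1 | intermediate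
12 | (5S,6R,1'S)-6-(cyclohex-2-en-1-yl)-2-methoxy-2,6-dimethyl-5,6-dihydro-2H-pyran-5-ol (hydroxyl cis to the C6 methyl group) | COC1(C)C=C[C@H](O)[C@@](C)([C@H]2CCCC=C2)O1 | intermediate
13 | [(5S,6R,1'S)-6-(cyclohex-2-en-1-yl)-2-methoxy-2,6-dimethyl-5,6-dihydro-2H-pyran-5-yloxy]triphenylphosphonium 4-nitrobenzoate (not isolated) | COC1(C)C=C[C@H](O[P+](c2ccccc2)(c3ccccc3)c4ccccc4)[C@@](C)([C@H]5CCCC=C5)O1.[O-]C(=O)c6ccc(cc6)[N+](=O)[O-] | intermediate
14 | (5R,6R,1'S)-6-(cyclohex-2-en-1-yl)-2-methoxy-2,6-dimethyl-5,6-dihydro-2H-pyran-5-yl 4-nitrobenzoate | COC1(C)C=C[C@@H](OC(=O)c2ccc(cc2)[N+](=O)[O-])[C@@](C)([C@H]3CCCC=C3)O1 | intermediate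
15 | (5R,6R,1'S)-6-(cyclohex-2-en-1-yl)-2-methoxy-2,6-dimethyl-5,6-dihydro-2H-pyran-5-ol (hydroxyl cis to the cyclohexenyl group) | COC1(C)C=C[C@@H](O)[C@@](C)([C@H]2CCCC=C2)O1 | intermediate
16 | (5R,6R,1'S)-5-(tert-butyldimethylsilyloxy)-6-(cyclohex-2-en-1-yl)-2-methoxy-2,6-dimethyl-5,6-dihydro-2H-pyran | COC1(C)C=C[C@@H](O[Si](C)(C)C(C)(C)C)[C@@](C)([C@H]2CCCC=C2)O1 | intermediate
17 | (5R,6R,1'S)-5-(tert-butyldimethylsilyloxy)-6-(cyclohex-2-en-1-yl)-2,2,6-trimethyl-5,6-dihydro-2H-pyran | CC1(C)C=C[C@@H](O[Si](C)(C)C(C)(C)C)[C@@](C)([C@H]2CCCC=C2)O1 | intermediate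
18 | 9-[(1'S,5'S)-1'-Pyr-cyclohexan-5'-yl]-9-borabicyclo[3.3.1]nonane (boron trans to Pyr; not isolated) | CC1(C)C=C[C@@H](O[Si](C)(C)C(C)(C)C)[C@@](C)([C@H]2CCC[C@H](B3C4CCCC3CCC4)C2)O1 | intermediate
19 | (1'S,5'S)-1'-Pyr-cyclohexan-5'-ol (hydroxyl trans to Pyr) | CC1(C)C=C[C@@H](O[Si](C)(C)C(C)(C)C)[C@@](C)([C@H]2CCC[C@H](O)C2)O1 | intermediate
20 | (1'S)-1'-Pyr-cyclohexan-5'-one | CC1(C)C=C[C@@H](O[Si](C)(C)C(C)(C)C)[C@@](C)([C@H]2CCCC(=O)C2)O1 | intermediate
21 | lithium enolate of 20 toward C4' (C4'=C5'; not isolated) | CC1(C)C=C[C@@H](O[Si](C)(C)C(C)(C)C)[C@@](C)([C@H]2CCC=C(O[Li])C2)O1 | intermediate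
22 | (1'S)-4'-chloro-1'-Pyr-cyclohexan-5'-one, C4' epimers | CC1(C)C=C[C@@H](O[Si](C)(C)C(C)(C)C)[C@@](C)([C@H]2CCC(Cl)C(=O)C2)O1 | intermediate
23 | lithium enolate of 22 at the chlorine-bearing carbon (C4'=C5'; not isolated) | CC1(C)C=C[C@@H](O[Si](C)(C)C(C)(C)C)[C@@](C)([C@H]2CCC(Cl)=C(O[Li])C2)O1 | intermediate
24 | (1'S,4'S)-4'-chloro-4'-methyl-1'-Pyr-cyclohexan-5'-one (chlorine equatorial, methyl axial) | CC1(C)C=C[C@@H](O[Si](C)(C)C(C)(C)C)[C@@](C)([C@H]2CC[C@](C)(Cl)C(=O)C2)O1 | intermediate
25 | (1'S,4'S,5'R)-4'-chloro-4'-methyl-1'-Pyr-cyclohexan-5'-ol (axial hydroxyl cis to chlorine) | CC1(C)C=C[C@@H](O[Si](C)(C)C(C)(C)C)[C@@](C)([C@H]2CC[C@](C)(Cl)[C@H](O)C2)O1 | intermediate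
26 | [(1'S,4'S,5'R)-4'-chloro-4'-methyl-1'-Pyr-cyclohexan-5'-yloxy]triphenylphosphonium bromide (not isolated) | CC1(C)C=C[C@@H](O[Si](C)(C)C(C)(C)C)[C@@](C)([C@H]2CC[C@](C)(Cl)[C@H](O[P+](c3ccccc3)(c4ccccc4)c5ccccc5)C2)O1.[Br-] | intermediate
27 | (1'S,4'S,5'S)-5'-bromo-4'-chloro-4'-methyl-1'-Pyr-cyclohexane | CC1(C)C=C[C@@H](O[Si](C)(C)C(C)(C)C)[C@@](C)([C@H]2CC[C@](C)(Cl)[C@@H](Br)C2)O1 | intermediate
28 | (2R,3R)-2-[(1S,3S,4S)-3-bromo-4-chloro-4-methylcyclohexyl]-2,6,6-trimethyl-3,6-dihydro-2H-pyran-3-ol | CC1(C)C=C[C@@H](O)[C@@](C)([C@H]2CC[C@](C)(Cl)[C@@H](Br)C2)O1 | target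

Total step count: 16. Longest linear sequence: 16 steps (from cyclohexa-1,3-diene).

Steps most likely to fail

Step 13 (C-methylation of the chloro enolate). What may go wrong: deprotonation on the C6' side followed by Favorskii-type collapse, Darzens-type self-condensation of the chloro enolate, or too little preference for axial attack. The fallback changes the nucleophile from a lithium enolate to a 3-chloro-1-azaallyl anion, which is less prone to self-condensation. It sets out from 22: condensation with isopropylamine (TiCl4, Et3N, Et2O, 0 °C) would give the N-isopropyl α-chloro ketimine F1. Deprotonation with LiN(i-Pr)2 at the chlorine-bearing carbon and methylation with iodomethane, again along the axial trajectory, would give the α-chloro-α-methyl ketimine F2. Hydrolysis in a two-phase oxalic acid buffer comes back to the route at 24.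

Step 15 (Appel bromination). What may go wrong: elimination of the activated axial hydroxyl toward C6', migration of the antiperiplanar axial C4' methyl group after ionisation, or no displacement at this neopentyl-type carbon. The fallback separates activation from displacement. It sets out from 25: Tf2O and pyridine (CH2Cl2, −40 °C) would give the C5' triflate F3. Displacement at or below 0 °C by n-Bu4NBr in toluene (SN2, inversion) comes back to the route at 27.

Step 9 (methylation of the C2 ketal). What may go wrong: methyl transfer to C4 of the ambident allylic oxocarbenium ion, or proton loss from the C2 methyl group to give a dienyl ether. The fallback adds the second methyl group to a carbonyl group instead of an oxocarbenium ion. It sets out from 16: mild hydrolysis (pyridinium 4-toluenesulfonate, wet acetone) would give the hemiketal F4. Through its open-chain methyl ketone tautomer this reacts with MeMgBr and CeCl3 (THF, −78 °C) to give the Z-configured tertiary diol F5. Cyclodehydration with catalytic camphorsulfonic acid (CH2Cl2, 0 °C), in which the C6 hydroxyl captures the tertiary allylic cation at C2, closes the same O1–C2 bond again and comes back to the route at 17.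

Further compounds

F1 | step 13 | (1'S)-4'-chloro-N-isopropyl-1'-Pyr-cyclohexan-5'-imine, C4' epimers | CC1(C)C=C[C@@H](O[Si](C)(C)C(C)(C)C)[C@@](C)([C@H]2CCC(Cl)C(=NC(C)C)C2)O1
F2 | step 13 | (1'S,4'S)-4'-chloro-4'-methyl-N-isopropyl-1'-Pyr-cyclohexan-5'-imine | CC1(C)C=C[C@@H](O[Si](C)(C)C(C)(C)C)[C@@](C)([C@H]2CC[C@](C)(Cl)C(=NC(C)C)C2)O1
F3 | step 15 | (1'S,4'S,5'R)-4'-chloro-4'-methyl-1'-Pyr-cyclohexan-5'-yl trifluoromethanesulfonate | CC1(C)C=C[C@@H](O[Si](C)(C)C(C)(C)C)[C@@](C)([C@H]2CC[C@](C)(Cl)[C@H](OS(=O)(=O)C(F)(F)F)C2)O1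
F4 | step 9 | (5R,6R,1'S)-5-(tert-butyldimethylsilyloxy)-6-(cyclohex-2-en-1-yl)-2,6-dimethyl-5,6-dihydro-2H-pyran-2-ol, C2 epimers | CC1(O)C=C[C@@H](O[Si](C)(C)C(C)(C)C)[C@@](C)([C@H]2CCCC=C2)O1
F5 | step 9 | (3Z,5R,6R)-5-(tert-butyldimethylsilyloxy)-6-[(S)-cyclohex-2-en-1-yl]-2-methylhept-3-ene-2,6-diol | CC(C)(O)/C=C\[C@@H](O[Si](C)(C)C(C)(C)C)[C@](C)(O)[C@H]1CCCC=C1
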